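The route rests on one disconnection: the cis C3–O and C2–isopropenyl bonds of the dihydrofuran ring (ring B) are traced back to the C2=C3 bond of a planar benzofuran. In one operation, catalyst-controlled epoxidation of this enol-ether bond and syn opening of the epoxide at C2 by tri(isopropenyl)aluminium dearomatize the furan ring and set both stereocentres. The step exploits ring oxygen O1, which makes C2=C3 electron-rich and stabilizes positive charge at C2. The precursor is 5-bromo-6,7-dimethoxybenzofuran, built in three regiochemically unambiguous steps from a salicylaldehyde. A bromine atom holds the place of the C5 acetyl group, which is introduced afterwards by lithiation and acylation, before the final angeloylation.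

Key step: step 5

Assumption: the (R,R) enantiomer of the manganese salen catalyst MnCl(salen) [trivalent manganese; salen = N,N'-bis(3,5-di-tert-butylsalicylidene)cyclohexane-1,2-diaminate] is taken to deliver oxygen to the face of C2=C3 that gives benzylic R at C3, as it does with indene. Should the sense prove opposite, the (S,S) catalyst is used and nothing else changes. Benzofuran numbering (O1, C2, C3, C3a, C4–C7, C7a) is used throughout; ring A is the benzene ring, ring B the furan ring.

Step 1
Reactants: 1 2-hydroxy-3,4-dimethoxybenzaldehyde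
Product: 2 5-bromo-2-hydroxy-3,4-dimethoxybenzaldehyde
Conditions: Br2 (1.05 equiv), NaOAc, AcOH, rt
Reagents that add atoms: bromine, BrBr
Why: Electrophilic aromatic bromination, in which C5 is para to the hydroxyl group and ortho to the 4-methoxy group, while the only other free position, C6, is meta to the hydroxyl group and ortho to the deactivating formyl group, so a single regioisomer should form.

Step 2
Reactants: 2 5-bromo-2-hydroxy-3,4-dimethoxybenzaldehyde, 3 ethyl bromoacetate
Product: 5 2-(4-bromo-6-formyl-2,3-dimethoxyphenoxy)acetic acid, via ethyl ester 4 (not isolated)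
Conditions: K2CO3, DMF, rt; then 2 M aq. NaOH, rt; HCl to pH 2
Reagents that add atoms: sodium hydroxide, [Na+].[OH-]
Why: Williamson ether synthesis of the phenoxide with the primary α-bromo ester followed by saponification (acyl–oxygen cleavage by hydroxide) in the same pot; at room temperature the ortho-formyl group should neither condense with the ester nor disproportionate.

Step 3
Reactants: 5 2-(4-bromo-6-formyl-2,3-dimethoxyphenoxy)acetic acid
Product: 6 5-bromo-6,7-dimethoxy-1-benzofuran
Conditions: Ac2O, NaOAc, AcOH, reflux
Reagents that add atoms: none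
Why: Intramolecular Perkin condensation of the mixed-anhydride enolate onto the ortho-formyl group followed by decarboxylative dehydration, the classical conversion of 2-formylphenoxyacetic acids into benzofurans unsubstituted at C2 and C3; the aryl bromide and the methyl ethers are inert to these conditions.

Step 4
Reactants: 7 2-bromopropene (3 equiv, one molecule for each isopropenyl ligand of 9)
Product: 9 tri(prop-1-en-2-yl)aluminium, via prop-1-en-2-yllithium 8 (not isolated)
Conditions: 7 (3.0 equiv), Li (1% Na, 6.3 equiv), Et2O, 0 °C to rt; AlCl3 (1.02 equiv), Et2O, 0 °C; solvent switch to toluene, filtration under argon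
Reagents that add atoms: aluminium chloride, Cl[Al](Cl)Cl; 2-bromopropene (second equivalent), C=C(C)Br; 2-bromopropene (third equivalent), C=C(C)Br
Why: Reductive lithiation of three molecules of the vinylic bromide followed by salt metathesis of the three alkenyllithium equivalents with one AlCl3 (3 C3H5Li + AlCl3 → Al(C3H5)3 + 3 LiCl), the standard route to homoleptic trialkenylalanes; a slight deficit of the lithium reagent avoids the unreactive tetraalkenylaluminate, and the toluene solution limits donor solvent to the ether bound to aluminium.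

Step 5
Reactants: 6 5-bromo-6,7-dimethoxy-1-benzofuran, 9 tri(prop-1-en-2-yl)aluminium
Product: 12 (2R,3R)-5-bromo-6,7-dimethoxy-2-(prop-1-en-2-yl)-2,3-dihydro-1-benzofuran-3-ol, via epoxide 10 (not isolated), via aluminium alkoxide 11 (not isolated)
Conditions: (R,R)-MnCl(salen) (10 mol%), dimethyldioxirane (DMDO, 1.1 equiv, dried CH2Cl2 solution prepared from acetone and KHSO5, slow addition), 4 Å MS, CH2Cl2, −78 °C; then 9 (4 equiv, toluene), −78 to −40 °C; aq. KNaC4H4O6
Reagents that add atoms: dimethyldioxirane, CC1(C)OO1
Why: Proposed new method: dimethyldioxirane oxidizes the trivalent manganese salen catalyst to a pentavalent oxo species that transfers oxygen to the electron-rich C2=C3 enol-ether bond of ring B and gives the cis-fused (2S,3R)-epoxide 10 under neutral, anhydrous conditions that epoxide and alane both tolerate; the alane then binds the epoxide oxygen, the C2–O bond ionizes to an O1-stabilized oxocarbenium–aluminate contact ion pair, and one isopropenyl ligand passes from aluminium to C2 through a five-membered transition state on the face that carries the C3–O–Al group. The closest known reaction types are the Jacobsen–Katsuki epoxidation of chromenes and isoflavones with dimethyldioxirane as water-free terminal oxidant, the dimethyldioxirane epoxidation of benzofurans to labile 2,3-epoxides, and the syn opening of 1,2-anhydro sugars by organoalanes. No ring is closed in the net reaction, since the oxirane is formed and opened again. C3 is set by the catalyst-controlled face of oxygen transfer, and C2 is set by retention, because ligand transfer inside the ion pair in a non-coordinating solvent places isopropenyl cis to the C3 oxygen. The step needs ionization at C2 and not at C3, and carbon–carbon bond formation faster than hydride shift or ring opening of the epoxide: O1 stabilizes the C2 cation, the 6-methoxy group is turned out of conjugation by its two ortho neighbours (Br at C5, OMe at C7), Br is inductively withdrawing meta to C3a, and an sp2 ligand migrates readily at −78 °C. Slow addition of the oxidant to substrate and catalyst keeps the uncatalysed racemic epoxidation small, and the bromine atom at C5 leaves no carbonyl group for the alane to attack.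

Step 6
Reactants: 12 (2R,3R)-5-bromo-6,7-dimethoxy-2-(prop-1-en-2-yl)-2,3-dihydro-1-benzofuran-3-ol, 13 N-methoxy-N-methylacetamide
Product: 16 1-[(2R,3R)-3-hydroxy-6,7-dimethoxy-2-(prop-1-en-2-yl)-2,3-dihydro-1-benzofuran-5-yl]ethan-1-one, via dilithio species 14 (not isolated), via lithium carbinolamine adduct 15 (not isolated)
Conditions: n-BuLi (2.2 equiv), THF, −78 °C; 13 (1.5 equiv), −78 to −20 °C; H2O
Reagents that add atoms: none
Why: Deprotonation of the hydroxyl group and bromine–lithium exchange give an aryllithium flanked by the 6-methoxy group, and its acylation by the N-methoxy-N-methylamide (Weinreb ketone synthesis) stops at the chelated tetrahedral adduct, so the methyl ketone appears only on work-up and is not attacked further; neither C2 nor C3 takes part, so both keep their configuration.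

Step 7
Reactants: 16 1-[(2R,3R)-3-hydroxy-6,7-dimethoxy-2-(prop-1-en-2-yl)-2,3-dihydro-1-benzofuran-5-yl]ethan-1-one, 17 angelic acid [(2Z)-2-methylbut-2-enoic acid]
Product: 19 (2R,3R)-5-acetyl-6,7-dimethoxy-2-(prop-1-en-2-yl)-2,3-dihydro-1-benzofuran-3-yl (2Z)-2-methylbut-2-enoate, via mixed anhydride 18 (not isolated)
Conditions: 17 (3 equiv), 2,4,6-trichlorobenzoyl chloride (3 equiv), Et3N (6 equiv), toluene, rt; then 16, toluene, 70 °C
Reagents that add atoms: none
Why: Yamaguchi esterification through the preformed 2,4,6-trichlorobenzoic mixed anhydride without a nucleophilic amine catalyst, conditions known to give angelates without Z to E isomerization to the tiglate; the alcohol attacks the less hindered angeloyl carbonyl group and the C3–O bond is not broken, so C3 stays R.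

Compound list
1 | 2-hydroxy-3,4-dimethoxybenzaldehyde | COc1ccc(C=O)c(O)c1OC | starting material
2 | 5-bromo-2-hydroxy-3,4-dimethoxybenzaldehyde | COc1c(Br)cc(C=O)c(O)c1OC | intermediate
3 | ethyl bromoacetate | CCOC(=O)CBr | starting material
4 | ethyl 2-(4-bromo-6-formyl-2,3-dimethoxyphenoxy)acetate | CCOC(=O)COc1c(C=O)cc(Br)c(OC)c1OC | intermediate
5 | 2-(4-bromo-6-formyl-2,3-dimethoxyphenoxy)acetic acid | OC(=O)COc1c(C=O)cc(Br)c(OC)c1OC | intermediate
6 | 5-bromo-6,7-dimethoxy-1-benzofuran | COc1c(Br)cc2ccoc2c1OC | intermediate
7 | 2-bromopropene | C=C(C)Br | starting material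
8 | prop-1-en-2-yllithium | C=C(C)[Li] | intermediate
9 | tri(prop-1-en-2-yl)aluminium (used as its ether-solvated toluene solution) | C=C(C)[Al](C(C)=C)C(C)=C | intermediate
10 | (2S,3R)-5-bromo-2,3-epoxy-6,7-dimethoxy-2,3-dihydro-1-benzofuran (oxirane oxygen bridging C2 and C3 on one face) | Brc1cc2[C@H]3O[C@H]3Oc2c(OC)c1OC | intermediate
11 | {[(2R,3R)-5-bromo-6,7-dimethoxy-2-(prop-1-en-2-yl)-2,3-dihydro-1-benzofuran-3-yl]oxy}di(prop-1-en-2-yl)aluminium | C=C(C)[C@H]1Oc2c(cc(Br)c(OC)c2OC)[C@H]1O[Al](C(C)=C)C(C)=C | intermediate
12 | (2R,3R)-5-bromo-6,7-dimethoxy-2-(prop-1-en-2-yl)-2,3-dihydro-1-benzofuran-3-ol (cis) | C=C(C)[C@H]1Oc2c(cc(Br)c(OC)c2OC)[C@H]1O | intermediate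
13 | N-methoxy-N-methylacetamide | CC(=O)N(C)OC | starting material
14 | lithium (2R,3R)-5-lithio-6,7-dimethoxy-2-(prop-1-en-2-yl)-2,3-dihydro-1-benzofuran-3-olate | C=C(C)[C@H]1Oc2c(cc([Li])c(OC)c2OC)[C@H]1O[Li] | intermediate
15 | dilithium salt of the tetrahedral adduct of 14 with 13 (carbinolamine carbon of undefined configuration, lost on work-up) | C=C(C)[C@H]1Oc2c(cc(C(C)(O[Li])N(C)OC)c(OC)c2OC)[C@H]1O[Li] | intermediate
16 | 1-[(2R,3R)-3-hydroxy-6,7-dimethoxy-2-(prop-1-en-2-yl)-2,3-dihydro-1-benzofuran-5-yl]ethan-1-one | C=C(C)[C@H]1Oc2c(cc(C(C)=O)c(OC)c2OC)[C@H]1O | intermediate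
17 | angelic acid, (2Z)-2-methylbut-2-enoic acid | C/C=C(/C)C(=O)O | starting material
18 | (2Z)-2-methylbut-2-enoic 2,4,6-trichlorobenzoic anhydride | C/C=C(/C)C(=O)OC(=O)c1c(Cl)cc(Cl)cc1Cl | intermediate
19 | (2R,3R)-5-acetyl-6,7-dimethoxy-2-(prop-1-en-2-yl)-2,3-dihydro-1-benzofuran-3-yl (2Z)-2-methylbut-2-enoate | C=C(C)[C@H]1Oc2c(cc(C(C)=O)c(OC)c2OC)[C@H]1OC(=O)/C(C)=C\C | target

Total step count: 7. Longest linear sequence: 6 (steps 1, 2, 3, 5, 6, 7); step 4 is a one-step side branch.

Steps most likely to fail

1. Step 5 (proposed new method). Three processes may defeat it: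
- oxygen transfer with poor facial selectivity, or through the uncatalysed racemic pathway;
- collapse of the epoxide by hydride shift or by ring opening before the carbon–carbon bond forms;
- delivery of isopropenyl from the opposite face by a second molecule of alane.

The fallback uses known chemistry and builds the C2–C3 bond by an aldol addition in place of the dearomatization. It sets out from 2 and comes back at 12. Alkylation of 2 with chloroacetone (K2CO3, NaI, acetone) should give 1-(4-bromo-6-formyl-2,3-dimethoxyphenoxy)propan-2-one F1. An enamine-mediated intramolecular aldol addition with proline, using the enantiomer that leads to the 2S,3R product, should give mainly the cis ketol 1-[(2S,3R)-5-bromo-3-hydroxy-6,7-dimethoxy-2,3-dihydro-1-benzofuran-2-yl]ethan-1-one F2. Silylation (TBSOTf, 2,6-lutidine, CH2Cl2, −78 °C) should give 1-[(2S,3R)-5-bromo-3-[(tert-butyldimethylsilyl)oxy]-6,7-dimethoxy-2,3-dihydro-1-benzofuran-2-yl]ethan-1-one F3, which can no longer dehydrate to the aromatic benzofuran. Petasis methylenation (Cp2TiMe2, toluene, 65 °C) should turn the acetyl group into the isopropenyl group of tert-butyl{[(2R,3R)-5-bromo-6,7-dimethoxy-2-(prop-1-en-2-yl)-2,3-dihydro-1-benzofuran-3-yl]oxy}dimethylsilane F4. Bu4NF in THF should then free alcohol 12.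

2. Step 7. The angeloyl double bond may isomerize to the E (tigloyl) geometry during activation, or the benzylic C3–O bond may ionize on heating and lead to elimination towards the aromatic benzofuran. The fallback builds the Z double bond on an ester that is already in place; it sets out from 16 and comes back at 19. Acylation of 16 with 2-[bis(2,2,2-trifluoroethoxy)phosphoryl]propanoic acid (EDC, catalytic DMAP, CH2Cl2, 0 °C) should give (2R,3R)-5-acetyl-6,7-dimethoxy-2-(prop-1-en-2-yl)-2,3-dihydro-1-benzofuran-3-yl 2-[bis(2,2,2-trifluoroethoxy)phosphoryl]propanoate F5. Still–Gennari olefination of F5 with acetaldehyde (KN(SiMe3)2, 18-crown-6, THF, −78 °C) should then give the Z ester 19 directly.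

3. Step 3. Condensation without decarboxylation, or resinification of the electron-rich aldehyde in hot anhydride, may erode the conversion to the benzofuran. The fallback separates ring formation from decarboxylation; it sets out from 2 and comes back at 6. Rap–Stoermer-type condensation of 2 with 3 (K2CO3, DMF, 100 °C) should give ethyl 5-bromo-6,7-dimethoxy-1-benzofuran-2-carboxylate F6. Saponification (NaOH, aqueous EtOH, then HCl) should give 5-bromo-6,7-dimethoxy-1-benzofuran-2-carboxylic acid F7. Protodecarboxylation (catalytic Ag2CO3, AcOH, DMSO, 120 °C) should then deliver 6.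

Further compounds
F1 | step 5 | 1-(4-bromo-6-formyl-2,3-dimethoxyphenoxy)propan-2-one | CC(=O)COc1c(C=O)cc(Br)c(OC)c1OC
F2 | step 5 | 1-[(2S,3R)-5-bromo-3-hydroxy-6,7-dimethoxy-2,3-dihydro-1-benzofuran-2-yl]ethan-1-one | CC(=O)[C@H]1Oc2c(cc(Br)c(OC)c2OC)[C@H]1O
F3 | step 5 | 1-[(2S,3R)-5-bromo-3-[(tert-butyldimethylsilyl)oxy]-6,7-dimethoxy-2,3-dihydro-1-benzofuran-2-yl]ethan-1-one | CC(=O)[C@H]1Oc2c(cc(Br)c(OC)c2OC)[C@H]1O[Si](C)(C)C(C)(C)C
F4 | step 5 | tert-butyl{[(2R,3R)-5-bromo-6,7-dimethoxy-2-(prop-1-en-2-yl)-2,3-dihydro-1-benzofuran-3-yl]oxy}dimethylsilane | C=C(C)[C@H]1Oc2c(cc(Br)c(OC)c2OC)[C@H]1O[Si](C)(C)C(C)(C)C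
F5 | step 7 | (2R,3R)-5-acetyl-6,7-dimethoxy-2-(prop-1-en-2-yl)-2,3-dihydro-1-benzofuran-3-yl 2-[bis(2,2,2-trifluoroethoxy)phosphoryl]propanoate (both epimers at the phosphonate-bearing carbon) | C=C(C)[C@H]1Oc2c(cc(C(C)=O)c(OC)c2OC)[C@H]1OC(=O)C(C)P(=O)(OCC(F)(F)F)OCC(F)(F)F
F6 | step 3 | ethyl 5-bromo-6,7-dimethoxy-1-benzofuran-2-carboxylate | CCOC(=O)c1cc2cc(Br)c(OC)c(OC)c2o1
F7 | step 3 | 5-bromo-6,7-dimethoxy-1-benzofuran-2-carboxylic acid | OC(=O)c1cc2cc(Br)c(OC)c(OC)c2o1
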